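**Assumption:** the SMILES is read as (S) at the diarylmethine carbon on ring A and (R) at the carbinol carbon, i.e. a (1S,2E,5R)-5-hydroxy-1,7-bis(4-hydroxyphenyl)hept-2-en-1-yl group at C-3' of the chalcone (acyl carbon = C-1' of ring A); all listed starting materials are taken as catalogue compounds.

## Retrosynthetic overview

1. Chalcone enone: made last by Claisen–Schmidt condensation of the ring-A acetyl group with 4-hydroxybenzaldehyde; the same basic step removes every phenol protecting group.
2. C2=C3 alkene of the heptenyl chain: cross-metathesis of a propenyl-bearing ring-A half with an (R)-homoallylic alcohol whose carbinol stereocentre is bought in (S)-epichlorohydrin.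
3. Ring A–C1 bond and the diarylmethine stereocentre: light-gated (photoacid) aromatic Claisen [3,3] shift of a 2'-O-[(S)-1-methyl-3-arylallyl] ether; 1,3-chirality transfer, and the acetyl group blocks the other ortho carbon.
4. That ether comes from Mitsunobu inversion of an (R,E)-allylic alcohol, itself made from bought (R)-but-3-en-2-ol and 4-acetoxystyrene by cross-metathesis.
5. No ring is constructed; all four benzene rings are bought and joined in the order: C1 hydroxyphenyl ring to ring A (steps 2–4), C7 hydroxyphenyl ring (step 7), ring B (step 8).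

## Route

Step 1
Reactants: 1 1-(2,4-dihydroxy-6-methoxyphenyl)ethan-1-one; 2 tert-butyldimethylsilyl chloride
Product: 3 1-[4-(tert-butyldimethylsilyloxy)-2-hydroxy-6-methoxyphenyl]ethan-1-one
Conditions: TBSCl (1.05 equiv), imidazole, DMF, 0 °C → rt
Reagents that add atoms: tert-butyldimethylsilyl chloride, CC(C)(C)[Si](C)(C)Cl
Why: Selective O-silylation of the free 4'-OH, because the 2'-OH is held in the hydrogen bond to the acetyl carbonyl and is much less nucleophilic.

Step 2
Reactants: 4 (R)-but-3-en-2-ol; 5 4-vinylphenyl acetate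
Product: 6 4-[(1E,3R)-3-hydroxybut-1-en-1-yl]phenyl acetate
Conditions: 5 (2.5 equiv), second-generation Hoveyda–Grubbs catalyst RuCl2(H2IMes)(=CH-C6H4-2-O-i-Pr) (3 mol%), 1,4-benzoquinone (10 mol%), CH2Cl2, 40 °C
Reagents that add atoms: 4-vinylphenyl acetate, CC(=O)Oc1ccc(C=C)cc1
Why: Olefin cross-metathesis of a styrene with a secondary allylic alcohol gives the E-alkene with loss of ethylene, and the bought carbinol stereocentre is not touched.

Step 3
Reactants: 3 1-[4-(tert-butyldimethylsilyloxy)-2-hydroxy-6-methoxyphenyl]ethan-1-one; 6 4-[(1E,3R)-3-hydroxybut-1-en-1-yl]phenyl acetate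
Product: 7 4-[(1E,3S)-3-[2-acetyl-5-(tert-butyldimethylsilyloxy)-3-methoxyphenoxy]but-1-en-1-yl]phenyl acetate
Conditions: PPh3, DIAD (slow addition), toluene, 0 °C → rt
Reagents that add atoms: none
Why: Mitsunobu etherification, in which SN2 attack of the 2'-phenoxide on the alkoxyphosphonium ion inverts the carbinol carbon from (R) to (S); the electron-poor acetoxyphenyl group disfavours ionisation and SN2' attack.

Step 4
Reactants: 7 4-[(1E,3S)-3-[2-acetyl-5-(tert-butyldimethylsilyloxy)-3-methoxyphenoxy]but-1-en-1-yl]phenyl acetate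
Product: 9 4-[(1S,2E)-1-[3-acetyl-6-(tert-butyldimethylsilyloxy)-2-hydroxy-4-methoxyphenyl]but-2-en-1-yl]phenyl acetate, via ortho-dienone 8 (not isolated)
Conditions: merocyanine photoacid 2-[(E)-2-(2-hydroxyphenyl)ethenyl]-3,3-dimethyl-1-(3-sulfonatopropyl)-3H-indol-1-ium (10 mol%), 470 nm LEDs, CH2Cl2/MeCN 9:1, −20 °C, N2; then Et3N in the dark
Reagents that add atoms: none
Why: Proposed new method: blue light converts the merocyanine into its metastable spiro form and releases a proton that is held in the six-membered chelate between the acetyl oxygen and the ether oxygen of 7, and this charge acceleration should let the aromatic Claisen [3,3] shift run at −20 °C through a chair transition state with the C-methyl group equatorial, so that C-3' bonds to the styryl terminus on the same face from which the C–O bond departs (suprafacial), the (S) carbinol carbon of 7 sets the (S) diarylmethine of 9, the new alkene is E, and dienone 8 enolises to the chelated phenol; C-3' is the only free ortho carbon, the acid exists only at a low photostationary level that vanishes in the dark, and the acetoxy group on the migrating aryl ring slows ionisation; the closest known reaction types are the thermal aromatic Claisen rearrangement with 1,3-chirality transfer and its Brønsted- or Lewis-acid (charge-accelerated) variants, and visible-light photoacid catalysis of other acid-promoted reactions, but photoacid gating of a Claisen shift on a chiral 1-methyl-3-arylallyl aryl ether has not been shown.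

Step 5
Reactants: 10 (S)-2-(chloromethyl)oxirane; 11 vinylmagnesium bromide
Product: 13 (S)-2-(prop-2-en-1-yl)oxirane, via (S)-1-chloropent-4-en-2-ol 12 (not isolated)
Conditions: 11 (1.2 equiv), CuI (5 mol%), THF, −40 °C; aq. NH4Cl; then NaOH (powder), Et2O, rt
Reagents that add atoms: vinylmagnesium bromide, C=C[Mg]Br
Why: Copper-catalysed Grignard opening at the epoxide CH2 followed by intramolecular Williamson closure of the chlorohydrin onto the former CH2Cl carbon; no bond at the stereocentre is made or broken, so the bought configuration is kept.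

Step 6
Reactants: 13 (S)-2-(prop-2-en-1-yl)oxirane; 14 tert-butyl[4-(chloromethyl)phenoxy]dimethylsilane
Product: 16 (R)-1-[4-(tert-butyldimethylsilyloxy)phenyl]hex-5-en-3-ol, via benzylic Grignard reagent 15 (not isolated)
Conditions: 14, Mg, THF, rt; then 13, CuI (10 mol%), THF, −30 → 0 °C
Reagents that add atoms: tert-butyl[4-(chloromethyl)phenoxy]dimethylsilane, CC(C)(C)[Si](C)(C)Oc1ccc(CCl)cc1
Why: Copper-catalysed SN2 opening of the terminal epoxide at its CH2 by the benzylic Grignard reagent; the C–O bond at the stereocentre is untouched, and the descriptor changes from S to R only because the substituent priorities change.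

Step 7
Reactants: 9 4-[(1S,2E)-1-[3-acetyl-6-(tert-butyldimethylsilyloxy)-2-hydroxy-4-methoxyphenyl]but-2-en-1-yl]phenyl acetate; 16 (R)-1-[4-(tert-butyldimethylsilyloxy)phenyl]hex-5-en-3-ol
Product: 17 4-[(1S,2E,5R)-1-[3-acetyl-6-(tert-butyldimethylsilyloxy)-2-hydroxy-4-methoxyphenyl]-7-[4-(tert-butyldimethylsilyloxy)phenyl]-5-hydroxyhept-2-en-1-yl]phenyl acetate
Conditions: 16 (3 equiv), second-generation Hoveyda–Grubbs catalyst RuCl2(H2IMes)(=CH-C6H4-2-O-i-Pr) (5 mol%), 1,4-benzoquinone (10 mol%), CH2Cl2, 40 °C
Reagents that add atoms: none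
Why: Olefin cross-metathesis of the propenyl group with a rapidly homodimerising terminal alkene is driven by loss of propene and is E-selective next to the branched diarylmethine carbon; benzoquinone suppresses ruthenium-hydride alkene migration and neither stereocentre is involved.

Step 8
Reactants: 17 4-[(1S,2E,5R)-1-[3-acetyl-6-(tert-butyldimethylsilyloxy)-2-hydroxy-4-methoxyphenyl]-7-[4-(tert-butyldimethylsilyloxy)phenyl]-5-hydroxyhept-2-en-1-yl]phenyl acetate; 18 4-hydroxybenzaldehyde
Product: 20 (2E)-1-{2,4-dihydroxy-3-[(1S,2E,5R)-5-hydroxy-1,7-bis(4-hydroxyphenyl)hept-2-en-1-yl]-6-methoxyphenyl}-3-(4-hydroxyphenyl)prop-2-en-1-one, via pentahydroxy ketone 19 (not isolated)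
Conditions: 18 (3 equiv), KOH (50% aq.), EtOH, N2, rt → 40 °C; then 1 M HCl to pH 4, 0 °C
Reagents that add atoms: 4-hydroxybenzaldehyde, O=Cc1ccc(O)cc1
Why: Hydroxide first cleaves the aryl acetate and both aryl silyl ethers, then Claisen–Schmidt aldol condensation (E1cB dehydration) of the methyl ketone with the aldehyde gives the E-enone; neither stereocentre carries a hydrogen acidic enough to epimerise under these conditions.

## Compound list

1 | 1-(2,4-dihydroxy-6-methoxyphenyl)ethan-1-one | CC(=O)c1c(O)cc(O)cc1OC | starting material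
2 | tert-butyldimethylsilyl chloride | CC(C)(C)[Si](C)(C)Cl | starting material
3 | 1-[4-(tert-butyldimethylsilyloxy)-2-hydroxy-6-methoxyphenyl]ethan-1-one | CC(=O)c1c(O)cc(O[Si](C)(C)C(C)(C)C)cc1OC | intermediate
4 | (R)-but-3-en-2-ol | C[C@@H](O)C=C | starting material
5 | 4-vinylphenyl acetate | CC(=O)Oc1ccc(C=C)cc1 | starting material
6 | 4-[(1E,3R)-3-hydroxybut-1-en-1-yl]phenyl acetate | C[C@@H](O)/C=C/c1ccc(OC(C)=O)cc1 | intermediate
7 | 4-[(1E,3S)-3-[2-acetyl-5-(tert-butyldimethylsilyloxy)-3-methoxyphenoxy]but-1-en-1-yl]phenyl acetate | CC(=O)c1c(O[C@@H](C)/C=C/c2ccc(OC(C)=O)cc2)cc(O[Si](C)(C)C(C)(C)C)cc1OC | intermediate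
8 | ortho-dienone, (6R)-2-acetyl-6-[(1R,2E)-1-(4-acetoxyphenyl)but-2-en-1-yl]-5-(tert-butyldimethylsilyloxy)-3-methoxycyclohexa-2,4-dien-1-one (side-chain descriptor is R by priority change only; geometry as in 9) | CC(=O)C1=C(OC)C=C(O[Si](C)(C)C(C)(C)C)[C@@H]([C@@H](/C=C/C)c2ccc(OC(C)=O)cc2)C1=O | intermediate
9 | 4-[(1S,2E)-1-[3-acetyl-6-(tert-butyldimethylsilyloxy)-2-hydroxy-4-methoxyphenyl]but-2-en-1-yl]phenyl acetate | CC(=O)c1c(O)c([C@@H](/C=C/C)c2ccc(OC(C)=O)cc2)c(O[Si](C)(C)C(C)(C)C)cc1OC | intermediate
10 | (S)-2-(chloromethyl)oxirane, (S)-epichlorohydrin | ClC[C@@H]1CO1 | starting material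
11 | vinylmagnesium bromide | C=C[Mg]Br | starting material
12 | (S)-1-chloropent-4-en-2-ol | ClC[C@@H](O)CC=C | intermediate
13 | (S)-2-(prop-2-en-1-yl)oxirane | C=CC[C@H]1CO1 | intermediate
14 | tert-butyl[4-(chloromethyl)phenoxy]dimethylsilane | CC(C)(C)[Si](C)(C)Oc1ccc(CCl)cc1 | starting material
15 | [4-(tert-butyldimethylsilyloxy)benzyl]magnesium chloride | CC(C)(C)[Si](C)(C)Oc1ccc(C[Mg]Cl)cc1 | intermediate
16 | (R)-1-[4-(tert-butyldimethylsilyloxy)phenyl]hex-5-en-3-ol | CC(C)(C)[Si](C)(C)Oc1ccc(CC[C@@H](O)CC=C)cc1 | intermediate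
17 | 4-[(1S,2E,5R)-1-[3-acetyl-6-(tert-butyldimethylsilyloxy)-2-hydroxy-4-methoxyphenyl]-7-[4-(tert-butyldimethylsilyloxy)phenyl]-5-hydroxyhept-2-en-1-yl]phenyl acetate | CC(=O)c1c(O)c([C@@H](/C=C/C[C@H](O)CCc2ccc(O[Si](C)(C)C(C)(C)C)cc2)c2ccc(OC(C)=O)cc2)c(O[Si](C)(C)C(C)(C)C)cc1OC | intermediate
18 | 4-hydroxybenzaldehyde | O=Cc1ccc(O)cc1 | starting material
19 | 1-{2,4-dihydroxy-3-[(1S,2E,5R)-5-hydroxy-1,7-bis(4-hydroxyphenyl)hept-2-en-1-yl]-6-methoxyphenyl}ethan-1-one | CC(=O)c1c(O)c([C@@H](/C=C/C[C@H](O)CCc2ccc(O)cc2)c2ccc(O)cc2)c(O)cc1OC | intermediate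
20 | (2E)-1-{2,4-dihydroxy-3-[(1S,2E,5R)-5-hydroxy-1,7-bis(4-hydroxyphenyl)hept-2-en-1-yl]-6-methoxyphenyl}-3-(4-hydroxyphenyl)prop-2-en-1-one | COc1cc(O)c([C@@H](/C=C/C[C@H](O)CCc2ccc(O)cc2)c2ccc(O)cc2)c(O)c1C(=O)/C=C/c1ccc(O)cc1 | target

## Step count and risks

Total step count: 8. Longest linear sequence: 5 steps (steps 2, 3, 4, 7, 8 from 4 and 5; equally steps 1, 3, 4, 7, 8 from 1).

**Step 4 (proposed new photoacid-gated Claisen shift).** The protonated ether may ionise to a 1-aryl-3-methylallyl cation instead of rearranging in concert. That would erode the enantiomeric purity, give [1,3] products or cleave 7 back to 3. Turnover at −20 °C may also be too slow. The fallback sets out from 7 and comes back at 9, and it gives up light and Brønsted acid altogether in favour of the classical thermal aromatic Claisen rearrangement, whose 1,3-chirality transfer through the chair transition state is established. Compound 7 is heated with tris(6,6,7,7,8,8,8-heptafluoro-2,2-dimethyl-3,5-octanedionato)europium, Eu(fod)3 (10 mol%), in CHCl3 at 60 °C, or without any additive in N,N-diethylaniline at 170 °C in a sealed tube. No new compound is made (F0).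

**Step 3 (Mitsunobu etherification).** The 2'-OH of 3 is chelated and flanked by the acetyl group, and 6 is a secondary allylic alcohol. Slow coupling, SN2' ether, diene formation by elimination or partial racemisation are all possible. The fallback sets out from 3 and 5 and comes back at 7. It replaces the inverting Mitsunobu step by a net-retention allylic etherification with zerovalent palladium, starting from the antipodal alcohol. (S)-but-3-en-2-ol F1 is cross-metathesised with 5 under the conditions of step 2 to give 4-[(1E,3S)-3-hydroxybut-1-en-1-yl]phenyl acetate F2. Methyl chloroformate and pyridine in CH2Cl2 at 0 °C convert this into 4-[(1E,3S)-3-(methoxycarbonyloxy)but-1-en-1-yl]phenyl acetate F3. F3 and 3 with Pd(PPh3)4 (2 mol%) in THF at rt then give 7 by double inversion: ionisation anti to the carbonate, then phenoxide attack anti to palladium at the methyl-bearing allyl terminus, which keeps the styrene conjugation. Carbon dioxide and methanol are lost.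

**Step 8 (one-pot deprotection and Claisen–Schmidt condensation).** The phenoxide of 18 is a poor electrophile and the polyphenolate of 19 a poor enolate precursor. Long reaction times on fully elaborated material invite flavanone formation and air oxidation. The fallback sets out from 17 and comes back at 20. It separates condensation from the final phenol release by using the aldehyde as its methoxymethyl ether. Compound 17 and 4-(methoxymethoxy)benzaldehyde F4 with KOH in EtOH at rt give (2E)-1-{2,4-dihydroxy-3-[(1S,2E,5R)-5-hydroxy-1,7-bis(4-hydroxyphenyl)hept-2-en-1-yl]-6-methoxyphenyl}-3-[4-(methoxymethoxy)phenyl]prop-2-en-1-one F5; the silyl and acetyl groups are lost in the same pot. Then 3 M HCl in MeOH at rt cleaves the acetal to give 20.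

## Further compounds

F0 | step 4 | none | none
F1 | step 3 | (S)-but-3-en-2-ol | C[C@H](O)C=C
F2 | step 3 | 4-[(1E,3S)-3-hydroxybut-1-en-1-yl]phenyl acetate | C[C@H](O)/C=C/c1ccc(OC(C)=O)cc1
F3 | step 3 | 4-[(1E,3S)-3-(methoxycarbonyloxy)but-1-en-1-yl]phenyl acetate | COC(=O)O[C@@H](C)/C=C/c1ccc(OC(C)=O)cc1
F4 | step 8 | 4-(methoxymethoxy)benzaldehyde | COCOc1ccc(C=O)cc1
F5 | step 8 | (2E)-1-{2,4-dihydroxy-3-[(1S,2E,5R)-5-hydroxy-1,7-bis(4-hydroxyphenyl)hept-2-en-1-yl]-6-methoxyphenyl}-3-[4-(methoxymethoxy)phenyl]prop-2-en-1-one | COCOc1ccc(/C=C/C(=O)c2c(O)c([C@@H](/C=C/C[C@H](O)CCc3ccc(O)cc3)c3ccc(O)cc3)c(O)cc2OC)cc1
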